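The route rests on disconnecting ring A (the 2,4-dihydroxy-6-pentylbenzoyl unit) back to an open 3,5,7-trioxododecanoyl chain: its carbonyl carbon, flanked on the ring by C2-OH and C6-pentyl with C4-OH beyond, is C1 of that chain, and the depside oxygen is O4 of ring B. In one operation a triketo acylketene, released from a pentyl diketo-dioxinone, acylates the free 4-OH of benzyl 2,4-dihydroxy-6-propylbenzoate and the resulting aryl triketo ester closes C2 onto C7 and aromatises, so ring A and the depside ester arise together. Ring B is made the same way with benzyl alcohol as the trap, and hydrogenolysis of the benzyl ester ends the route.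

Key step: step 7

Remark on the chemistry: the open-chain polyketide intermediates are drawn as keto tautomers although they should exist largely as enols, and the cyclic aldols 10 and 17 should form as mixtures of stereoisomers whose two stereocentres vanish on aromatisation; the target has no stereocentre and no stereogenic double bond.

Step 1
Reactants: 1 2,2,6-trimethyl-4H-1,3-dioxin-4-one; 2 acetyl chloride
Product: 3 2,2-dimethyl-6-(2-oxopropyl)-4H-1,3-dioxin-4-one
Conditions: 1 (2.0 equiv), LiN(SiMe3)2 (2.0 equiv), THF, −78 °C; 2 (1.0 equiv), −78 °C; 1 M HCl quench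
Reagents that add atoms: none
Why: LiN(SiMe3)2 removes a proton from the 6-methyl group to give the extended lithium dienolate, which is C-acylated at its terminal carbon by the acid chloride (vinylogous Claisen-type acylation), and the twofold excess of dienolate takes up the acidic methylene proton of 3 so that a second acylation is avoided.

Step 2
Reactants: 4 butanoyl chloride
Product: 5 N-methoxy-N-methylbutanamide
Conditions: MeNH(OMe)·HCl (1.1 equiv), pyridine (2.2 equiv), CH2Cl2, 0 °C to rt
Reagents that add atoms: N,O-dimethylhydroxylamine hydrochloride, CNOC.Cl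
Why: Nucleophilic acyl substitution of an unhindered acid chloride by N,O-dimethylhydroxylamine (Weinreb amide formation) is fast at 0 °C, with pyridine taking up the HCl.

Step 3
Reactants: 3 2,2-dimethyl-6-(2-oxopropyl)-4H-1,3-dioxin-4-one; 5 N-methoxy-N-methylbutanamide
Product: 6 6-(2,4-dioxoheptyl)-2,2-dimethyl-4H-1,3-dioxin-4-one
Conditions: 3, LiN(i-Pr)2 (2.2 equiv), THF, −78 °C; 5 (0.9 equiv), −78 to −20 °C; cold 1 M HCl quench
Reagents that add atoms: none
Why: Two equivalents of LiN(i-Pr)2 convert 3 into its dilithium dianion, which reacts at the last-formed terminal carbanion as 1,3-dicarbonyl dianions do, and the crossed Claisen acylation by the Weinreb amide stops at the chelated tetrahedral adduct, so that the 1,3-diketone appears only on acidic work-up.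

Step 4
Reactants: 6 6-(2,4-dioxoheptyl)-2,2-dimethyl-4H-1,3-dioxin-4-one; 7 benzyl alcohol
Product: 11 benzyl 2,4-dihydroxy-6-propylbenzoate, via acylketene 8 (not isolated), via benzyl 3,5,7-trioxodecanoate 9 (not isolated), via cyclic aldol 10 (not isolated)
Conditions: 7 (1.5 equiv), PhMe, 110 °C; then K2CO3, i-PrOH–CH2Cl2, rt; then HCl, MeOH, rt
Reagents that add atoms: none
Why: Retro-[4+2] loss of acetone gives acylketene 8, benzyl alcohol adds to it to give 9, carbonate brings about the C2-to-C7 intramolecular aldol to 10 and acid dehydrates 10 to the arene (acylketene trapping followed by aldol aromatisation to a resorcylate, established for aliphatic alcohols), the hindered benzoate being inert to ester exchange during the short methanolic acid treatment.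

Step 5
Reactants: 12 hexanoyl chloride
Product: 13 N-methoxy-N-methylhexanamide
Conditions: MeNH(OMe)·HCl (1.1 equiv), pyridine (2.2 equiv), CH2Cl2, 0 °C to rt
Reagents that add atoms: N,O-dimethylhydroxylamine hydrochloride, CNOC.Cl
Why: Weinreb amide formation by nucleophilic acyl substitution, as in step 2.

Step 6
Reactants: 3 2,2-dimethyl-6-(2-oxopropyl)-4H-1,3-dioxin-4-one; 13 N-methoxy-N-methylhexanamide
Product: 14 6-(2,4-dioxononyl)-2,2-dimethyl-4H-1,3-dioxin-4-one
Conditions: 3, LiN(i-Pr)2 (2.2 equiv), THF, −78 °C; 13 (0.9 equiv), −78 to −20 °C; cold 1 M HCl quench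
Reagents that add atoms: none
Why: Crossed Claisen acylation of the dilithium dianion of 3 at its terminal carbon by a Weinreb amide, as in step 3, the stable tetrahedral adduct preventing over-addition.

Step 7
Reactants: 14 6-(2,4-dioxononyl)-2,2-dimethyl-4H-1,3-dioxin-4-one; 11 benzyl 2,4-dihydroxy-6-propylbenzoate
Product: 18 benzyl 4-[(2,4-dihydroxy-6-pentylbenzoyl)oxy]-2-hydroxy-6-propylbenzoate, via acylketene 15 (not isolated), via aryl triketo ester 16 (not isolated), via cyclic aldol 17 (not isolated)
Conditions: 14 added slowly to 11 (2.0 equiv, excess recovered), PhMe, 110 °C, N2 sweep, short heating; cool to 0 °C; Et3N (2.0 equiv), CH2Cl2, 0 °C to rt; then HCl (4 M in 1,4-dioxane), rt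
Reagents that add atoms: none
Why: Proposed new method: heating 14 expels acetone by retro-[4+2] to give acylketene 15, whose ketene carbon is captured by the 4-OH of 11 to form the depside C(=O)-O bond in aryl triketo ester 16; Et3N then enolises C2 (between the aryl ester and the C3 ketone), this carbon adds to the C7 pentyl ketone to give carbocycle 17, and anhydrous HCl dehydrates 17, which tautomerises to ring A. The closest known reaction type is the thermolysis of diketo-dioxinones with capture of the ketene by aliphatic alcohols and aldol aromatisation to alkyl resorcylates, together with the known acetoacetylation of phenols by dioxinone-derived acylketenes; what is new is carrying the aldol aromatisation through on an aryl ester. The one ring closed is the six-membered carbocycle of ring A, formed through the C2-C7 bond by a 6-exo-trig attack on the ketone (6-enolendo-exo-trig through the C2=C3 enolate, a favoured mode), and no stereocentre survives the aromatisation. Site selectivity for O4 over O2 of 11 is needed; it rests on the 2-OH being held in a hydrogen bond to the benzyl ester carbonyl and crowded by that ester, and on the excess of 11, which lets each ketene meet a fresh phenol. Chemoselectivity for C-C aldol closure over expulsion of the ring B phenoxide (pyranone formation or reversion to the ketene) is also needed and is sought through base-free trapping with short heating, an alcohol-free amine base at low temperature and a non-nucleophilic acid for the dehydration.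

Step 8
Reactants: 18 benzyl 4-[(2,4-dihydroxy-6-pentylbenzoyl)oxy]-2-hydroxy-6-propylbenzoate
Product: 19 4-[(2,4-dihydroxy-6-pentylbenzoyl)oxy]-2-hydroxy-6-propylbenzoic acid (CNP0324314.0)
Conditions: H2 (1 atm), 10% Pd/C, EtOAc, rt
Reagents that add atoms: none
Why: Hydrogenolysis of the benzylic C-O bond of the ester on palladium should free the acid under neutral conditions at room temperature, leaving the depside aryl ester, the phenols and both arenes untouched (benzyl ester hydrogenolysis).

Compound list
1 | 2,2,6-trimethyl-4H-1,3-dioxin-4-one | CC1=CC(=O)OC(C)(C)O1 | starting material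
2 | acetyl chloride | CC(=O)Cl | starting material
3 | 2,2-dimethyl-6-(2-oxopropyl)-4H-1,3-dioxin-4-one | CC(=O)CC1=CC(=O)OC(C)(C)O1 | intermediate
4 | butanoyl chloride | CCCC(=O)Cl | starting material
5 | N-methoxy-N-methylbutanamide | CCCC(=O)N(C)OC | intermediate
6 | 6-(2,4-dioxoheptyl)-2,2-dimethyl-4H-1,3-dioxin-4-one | CCCC(=O)CC(=O)CC1=CC(=O)OC(C)(C)O1 | intermediate
7 | benzyl alcohol | OCc1ccccc1 | starting material
8 | acylketene dec-1-ene-1,3,5,7-tetrone (not isolated) | CCCC(=O)CC(=O)CC(=O)C=C=O | intermediate
9 | benzyl 3,5,7-trioxodecanoate (not isolated) | CCCC(=O)CC(=O)CC(=O)CC(=O)OCc1ccccc1 | intermediate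
10 | cyclic aldol, benzyl 2-hydroxy-4,6-dioxo-2-propylcyclohexane-1-carboxylate (mixture of stereoisomers, not isolated) | CCCC1(O)CC(=O)CC(=O)C1C(=O)OCc1ccccc1 | intermediate
11 | benzyl 2,4-dihydroxy-6-propylbenzoate | CCCc1cc(O)cc(O)c1C(=O)OCc1ccccc1 | intermediate
12 | hexanoyl chloride | CCCCCC(=O)Cl | starting material
13 | N-methoxy-N-methylhexanamide | CCCCCC(=O)N(C)OC | intermediate
14 | 6-(2,4-dioxononyl)-2,2-dimethyl-4H-1,3-dioxin-4-one | CCCCCC(=O)CC(=O)CC1=CC(=O)OC(C)(C)O1 | intermediate
15 | acylketene dodec-1-ene-1,3,5,7-tetrone (not isolated) | CCCCCC(=O)CC(=O)CC(=O)C=C=O | intermediate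
16 | aryl triketo ester, benzyl 2-hydroxy-6-propyl-4-[(3,5,7-trioxododecanoyl)oxy]benzoate (not isolated) | CCCCCC(=O)CC(=O)CC(=O)CC(=O)Oc1cc(O)c(C(=O)OCc2ccccc2)c(CCC)c1 | intermediate
17 | cyclic aldol, benzyl 2-hydroxy-4-{[(2-hydroxy-4,6-dioxo-2-pentylcyclohexyl)carbonyl]oxy}-6-propylbenzoate (mixture of stereoisomers, not isolated) | CCCCCC1(O)CC(=O)CC(=O)C1C(=O)Oc1cc(O)c(C(=O)OCc2ccccc2)c(CCC)c1 | intermediate
18 | benzyl 4-[(2,4-dihydroxy-6-pentylbenzoyl)oxy]-2-hydroxy-6-propylbenzoate | CCCCCc1cc(O)cc(O)c1C(=O)Oc1cc(O)c(C(=O)OCc2ccccc2)c(CCC)c1 | intermediate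
19 | 4-[(2,4-dihydroxy-6-pentylbenzoyl)oxy]-2-hydroxy-6-propylbenzoic acid | CCCCCc1cc(O)cc(O)c1C(=O)Oc1cc(O)c(C(=O)O)c(CCC)c1 | target

Total step count: 8
Longest linear sequence: 5 steps (steps 1, 3, 4, 7 and 8, from 1 to 19)

Steps most likely to fail

Step 7 (proposed new method). Three processes could defeat it. The ring B phenoxide may be expelled from the aryl triketo ester, either by lactonisation of the C5 enol oxygen onto C1 to a 4-hydroxy-2-pyranone or by reversion to the ketene, faster than the C2-C7 aldol closes. The ketene may be captured by its own enol because a phenol adds more slowly than an aliphatic alcohol. Acylation may also occur at O2 or twice. The fallback builds ring A separately and joins the rings by a classical depside esterification; it sets out from 14 and 11 and returns to the route at 19. Compound 14 would be heated with allyl alcohol in toluene at 110 °C so that acylketene 15 is trapped as allyl 3,5,7-trioxododecanoate F1, which K2CO3 in i-PrOH–CH2Cl2 would cyclise to allyl 2-hydroxy-4,6-dioxo-2-pentylcyclohexane-1-carboxylate F2 and methanolic HCl would dehydrate to allyl 2,4-dihydroxy-6-pentylbenzoate F3 (the chemistry of step 4). Benzylation of both phenols (BnBr, K2CO3, DMF, 60 °C) would give allyl 2,4-bis(benzyloxy)-6-pentylbenzoate F4, and allyl transfer to morpholine catalysed by Pd(PPh3)4 (zerovalent palladium) would free 2,4-bis(benzyloxy)-6-pentylbenzoic acid F5. Activation of F5 as its mixed trifluoroacetic anhydride ((CF3CO)2O, toluene, rt) in the presence of 11 would acylate the 4-OH and give benzyl 4-{[2,4-bis(benzyloxy)-6-pentylbenzoyl]oxy}-2-hydroxy-6-propylbenzoate F6, and hydrogenolysis (H2, 10% Pd/C, EtOAc) would remove all three benzyl groups and deliver 19.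

Step 6 (step 3 is the same reaction and shares the risk). Proton transfer from the α-methylene of the Weinreb amide to the dianion, incomplete formation of the dianion, or reaction at oxygen could leave the Claisen acylation at low conversion. The fallback replaces the strong-base dianion by soft enolisation of a doubly activated methylene; it sets out from 1 and 12 and returns at 14. The dienolate of 1 (LiN(SiMe3)2, THF, −78 °C) would be acylated with allyl 3-chloro-3-oxopropanoate to give allyl 4-(2,2-dimethyl-4-oxo-4H-1,3-dioxin-6-yl)-3-oxobutanoate F7. MgCl2 and pyridine in CH2Cl2 would then direct C-acylation by 12 at the methylene between the ketone and the allyl ester, giving allyl 2-[(2,2-dimethyl-4-oxo-4H-1,3-dioxin-6-yl)acetyl]-3-oxooctanoate F8. Pd(PPh3)4 with morpholine would remove the allyl group, and the β-keto acid so formed would lose CO2 to give 14.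

Step 4. The ketene may be consumed by intramolecular capture through its own enol (pyranone formation) before benzyl alcohol adds, or the ester may exchange during the base and acid treatment. The fallback aromatises before the dioxinone is opened and so avoids the free ketene; it sets out from 6 and returns at 11. Treatment of 6 with Et3N in CH2Cl2 at rt should bring the dioxinone α-carbon onto the terminal ketone (aldol, then dehydration) with the dioxinone intact, giving 7-hydroxy-2,2-dimethyl-5-propyl-4H-1,3-benzodioxin-4-one F9. Heating F9 with sodium benzyloxide (BnOH, NaH, THF, 60 °C) would open the benzodioxinone by acyl substitution with loss of acetone and give 11 after acidic work-up.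

Further compounds
F1 | step 7 | allyl 3,5,7-trioxododecanoate | CCCCCC(=O)CC(=O)CC(=O)CC(=O)OCC=C
F2 | step 7 | allyl 2-hydroxy-4,6-dioxo-2-pentylcyclohexane-1-carboxylate (mixture of stereoisomers) | CCCCCC1(O)CC(=O)CC(=O)C1C(=O)OCC=C
F3 | step 7 | allyl 2,4-dihydroxy-6-pentylbenzoate | CCCCCc1cc(O)cc(O)c1C(=O)OCC=C
F4 | step 7 | allyl 2,4-bis(benzyloxy)-6-pentylbenzoate | CCCCCc1cc(OCc2ccccc2)cc(OCc2ccccc2)c1C(=O)OCC=C
F5 | step 7 | 2,4-bis(benzyloxy)-6-pentylbenzoic acid | CCCCCc1cc(OCc2ccccc2)cc(OCc2ccccc2)c1C(=O)O
F6 | step 7 | benzyl 4-{[2,4-bis(benzyloxy)-6-pentylbenzoyl]oxy}-2-hydroxy-6-propylbenzoate | CCCCCc1cc(OCc2ccccc2)cc(OCc2ccccc2)c1C(=O)Oc1cc(O)c(C(=O)OCc2ccccc2)c(CCC)c1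
F7 | step 6 | allyl 4-(2,2-dimethyl-4-oxo-4H-1,3-dioxin-6-yl)-3-oxobutanoate | C=CCOC(=O)CC(=O)CC1=CC(=O)OC(C)(C)O1
F8 | step 6 | allyl 2-[(2,2-dimethyl-4-oxo-4H-1,3-dioxin-6-yl)acetyl]-3-oxooctanoate | CCCCCC(=O)C(C(=O)OCC=C)C(=O)CC1=CC(=O)OC(C)(C)O1
F9 | step 4 | 7-hydroxy-2,2-dimethyl-5-propyl-4H-1,3-benzodioxin-4-one | CCCc1cc(O)cc2OC(C)(C)OC(=O)c12
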